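(R)-Carvone supplies ten skeletal carbons in place: the six of ring B, the methyl on C8 and, as its isopropenyl group on the future C5 stereocentre, C4 with C18 and C19. The key step exploits this overlap, so the plan rests on disconnecting C3–C4 in ring A. Hydrogen atom transfer from an iron hydride to the C18-oxygenated isopropenyl group gives a tertiary C4 radical. This radical closes ring A by 6-endo attack on a C1 vinyl ketone and creates the quaternary C4 centre at once. Precursor 12 is carvone bearing on C10 a methyl and, trans to C4, an acryloyl group, plus a bulky TBDPS ether on C18.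

Key step: step 8

Remark on the chemistry:
- Labdane numbering is used for every compound. Ring A is C1–C5 and C10, ring B is C5–C10, C17 sits on C8, C18 and C19 on C4, C20 on C10, and the side chain is C11–C13.
- α is the face of H5 and β is the face of C20. TBDPS = tert-butyldiphenylsilyl.
- The target is read as 4R,5R,8R,9R,10S. This means 4α-CO2H (C18, equatorial), 4β-Me (C19, axial), 5α-H, 8α-OAc, 8β-Me, 9α-H (side chain β, equatorial) and 10β-Me.
- Centres or geometries that the following step erases are carried as mixtures: C10 in 8, C1 in 11, C8 in 17, and C9=C11 in 23.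

Step 1
Reactants: 1 (R)-(−)-carvone
Product: 2 (5R)-5-(3-chloroprop-1-en-2-yl)-2-methylcyclohex-2-en-1-one
Conditions: Ca(OCl)2, CO2 (s), CH2Cl2–H2O, 0 °C
Reagents that add atoms: calcium hypochlorite, [Ca+2].[O-]Cl.[O-]Cl
Why: Ene-type allylic chlorination by HOCl picks the electron-rich 1,1-disubstituted alkene over the electron-poor enone and regenerates the 1,1-disubstituted double bond beside the new CH2Cl (C18), with C5 untouched.

Step 2
Reactants: 2 (5R)-5-(3-chloroprop-1-en-2-yl)-2-methylcyclohex-2-en-1-one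
Product: 3 (5R)-5-(3-acetoxyprop-1-en-2-yl)-2-methylcyclohex-2-en-1-one
Conditions: KOAc, NaI (cat.), DMF, 60 °C
Reagents that add atoms: potassium acetate, [K+].CC(=O)[O-]
Why: SN2 displacement of a primary allylic chloride by acetate, a base too weak to disturb the enone or C5.

Step 3
Reactants: 3 (5R)-5-(3-acetoxyprop-1-en-2-yl)-2-methylcyclohex-2-en-1-one
Product: 4 (5R)-5-(3-hydroxyprop-1-en-2-yl)-2-methylcyclohex-2-en-1-one
Conditions: K2CO3 (cat.), MeOH, 0 °C
Reagents that add atoms: none
Why: Carbonate-catalysed transesterification frees the primary allylic alcohol under conditions too mild for isomerisation of the enone.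

Step 4
Reactants: 4 (5R)-5-(3-hydroxyprop-1-en-2-yl)-2-methylcyclohex-2-en-1-one
Product: 5 (5R)-5-[3-(TBDPS-oxy)prop-1-en-2-yl]-2-methylcyclohex-2-en-1-one
Conditions: TBDPSCl, imidazole, DMF, rt
Reagents that add atoms: tert-butyl(chloro)diphenylsilane, CC(C)(C)[Si](Cl)(c1ccccc1)c1ccccc1
Why: Imidazole-promoted silylation of a primary alcohol; TBDPS is chosen because its bulk widens the steric gap between the two C4 substituents in step 8 and because it outlasts the bases, palladium, peracid and SmI2 that follow.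

Step 5
Reactants: 5 (5R)-5-[3-(TBDPS-oxy)prop-1-en-2-yl]-2-methylcyclohex-2-en-1-one; 6 iodomethane
Product: 8 (5R,6S)-2,6-dimethyl-5-[3-(TBDPS-oxy)prop-1-en-2-yl]cyclohex-2-en-1-one (trans epimer drawn; both C10 epimers are carried on), via lithium dienolate 7 (not isolated)
Conditions: LDA, THF, −78 °C; MeI, −78 → 0 °C
Reagents that add atoms: iodomethane (reactant 6), CI
Why: Kinetic α′-deprotonation gives the cross-conjugated dienolate, whose SN2 methylation at C10 enters mainly anti to the C5 side chain; the outcome at C10 is irrelevant because this carbon is planarised again in step 6.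

Step 6
Reactants: 8 (5R,6S)-2,6-dimethyl-5-[3-(TBDPS-oxy)prop-1-en-2-yl]cyclohex-2-en-1-one; 9 acrolein
Product: 11 (5S,6R)-6-(1-hydroxyprop-2-en-1-yl)-2,6-dimethyl-5-[3-(TBDPS-oxy)prop-1-en-2-yl]cyclohex-2-en-1-one (C1 carbinol epimers; C1 trans to C4), via lithium enolate 10 (not isolated)
Conditions: LDA, THF, −78 → 0 → −78 °C; acrolein, −78 °C; AcOH quench at −78 °C
Reagents that add atoms: acrolein (reactant 9), C=CC=O
Why: Aldol 1,2-addition of the tetrasubstituted lithium enolate; allylic strain with the C10 methyl holds the C5 side chain pseudo-axial, so the aldehyde arrives on the opposite face and quaternary C10 forms with C1 trans to C4 (C20 cis to C4), while the cold acid quench forestalls retro-aldol.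

Step 7
Reactants: 11 aldol adduct (C1 carbinol epimers)
Product: 12 (5S,6R)-6-acryloyl-2,6-dimethyl-5-[3-(TBDPS-oxy)prop-1-en-2-yl]cyclohex-2-en-1-one (10-acryloyl-10-methyl-18-silyloxy carvone; acryloyl trans to C4)
Conditions: Dess–Martin periodinane, CH2Cl2, 0 °C → rt
Reagents that add atoms: none
Why: Dess–Martin oxidation of the secondary allylic alcohol under near-neutral conditions merges both carbinol epimers into the vinyl ketone without retro-aldol or retro-Claisen cleavage at quaternary C10.

Step 8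
Reactants: 12 10-acryloyl-10-methyl-18-TBDPS-oxy carvone
Product: 13 18-(TBDPS-oxy)-11,12,13,14,15,16-hexanorlabd-7-ene-1,9-dione (trans-fused; 5α-H, 10β-Me, 4β-Me axial, 4α-CH2OTBDPS equatorial)
Conditions: Fe(acac)3 (30 mol %), Ph(i-PrO)SiH2 (2 equiv, slow addition), i-PrOH–THF, 0.01 M, Ar, rt → 40 °C
Reagents that add atoms: none
Why: An iron hydride made from Fe(acac)3 and the silane hands H• to the unhindered =CH2 (future C19), the nucleophilic tertiary C4 radical adds to the terminal carbon C3 of the C1 vinyl ketone, and the resulting C2 radical is reduced by Fe(II) and protonated by i-PrOH. The closest known reaction type is the intramolecular iron-mediated reductive olefin coupling (MHAT Giese cyclisation) that closes decalins at quaternary carbons. Ring A closes 6-endo-trig, since the 5-exo mode would strike the α-carbon C2 against the polarity of the enone and leave a primary radical. C4 is the only new stereocentre: in the chair transition state the substituent that becomes axial is pressed against the axial C20 methyl, so the CH2OTBDPS arm takes the equatorial α site beside H5 and the new C19 methyl goes axial β. The trans fusion is inherited from 12, where C1 and C4 are trans-diequatorial on ring B. The step needs HAT at the 1,1-disubstituted alkene only, which is secured because the vinyl ketone and the trisubstituted C7=C8 enone are electron-poor and slow toward the hydride, because C7 could be reached only through a four-membered ring, and because high dilution under argon suppresses intermolecular addition and O2 capture, while the poorly nucleophilic i-PrOH spares the non-enolisable β-diketone.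

Step 9
Reactants: 13 18-(TBDPS-oxy)-hexanorlabd-7-ene-1,9-dione
Product: 15 Δ1 enol triflate of 13 (C1–OTf; Δ7-en-9-one unchanged), via potassium C1 enolate 14 (not isolated)
Conditions: KHMDS (1.05 equiv), THF, −78 °C; PhNTf2, −78 → 0 °C
Reagents that add atoms: N-phenylbis(trifluoromethanesulfonimide), O=S(=O)(N(c1ccccc1)S(=O)(=O)C(F)(F)F)C(F)(F)F
Why: Kinetic deprotonation takes the only α-hydrogens present (C2–H, because C10 is quaternary and the enone can lose only a slower γ-hydrogen), and O-sulfonylation of the enolate gives the enol triflate.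

Step 10
Reactants: 15 Δ1 enol triflate
Product: 16 18-(TBDPS-oxy)-hexanorlabda-1,7-dien-9-one
Conditions: Pd(OAc)2 (5 mol %), PPh3, HCO2H, Et3N, DMF, 60 °C
Reagents that add atoms: none
Why: Palladium-catalysed formate hydrogenolysis of an enol triflate (oxidative addition, decarboxylation of formate, reductive elimination) replaces C1–O by C1–H without a C1 radical or a β-hydroxy ketone next to the C9 carbonyl, so acyl migration and retro-aldol are avoided.

Step 11
Reactants: 16 18-(TBDPS-oxy)-hexanorlabda-1,7-dien-9-one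
Product: 17 18-(TBDPS-oxy)-hexanorlabdan-9-one (C8 epimers)
Conditions: H2 (1 atm), Pd/C, EtOAc, rt
Reagents that add atoms: none
Why: Heterogeneous hydrogenation saturates the Δ1 alkene and the conjugated Δ7 alkene in one operation and spares the hindered C9 ketone and the silyl ether; the C8 configuration does not matter because C8 is planarised in step 12.

Step 12
Reactants: 17 18-(TBDPS-oxy)-hexanorlabdan-9-one
Product: 19 Δ8(9) enol triflate of 17 (C9–OTf), via potassium C9 enolate 18 (not isolated)
Conditions: KHMDS, THF, −78 → 0 °C; PhNTf2, 0 °C → rt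
Reagents that add atoms: N-phenylbis(trifluoromethanesulfonimide), O=S(=O)(N(c1ccccc1)S(=O)(=O)C(F)(F)F)C(F)(F)F
Why: C8–H is the only enolisable position of the C9 ketone, so enolate formation and O-triflation give the tetrasubstituted enol triflate as one regioisomer, as with 2,2,6-trimethylcyclohexanone.

Step 13
Reactants: 19 Δ8(9) enol triflate; 20 benzyl acrylate
Product: 21 benzyl (11E)-18-(TBDPS-oxy)-14,15,16-trinorlabda-8,11-dien-13-oate
Conditions: Pd(OAc)2 (10 mol %), PPh3, Et3N, DMF, 75 °C
Reagents that add atoms: benzyl acrylate (reactant 20), C=CC(=O)OCc1ccccc1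
Why: Heck reaction of an enol triflate with an acrylate forms C9–C11 and brings in C11–C13 at once, and syn insertion followed by syn β-hydride elimination gives the (E)-dienoate.

Step 14
Reactants: 21 benzyl (11E)-dienoate
Product: 22 benzyl (11E)-8α,9α-epoxy-18-(TBDPS-oxy)-14,15,16-trinorlabd-11-en-13-oate
Conditions: mCPBA, CH2Cl2, 0 °C
Reagents that add atoms: 3-chloroperoxybenzoic acid, O=C(OO)c1cccc(Cl)c1
Why: Prilezhaev epoxidation picks the electron-rich tetrasubstituted γ,δ-alkene (twisted out of conjugation as in β-ionone) over the enoate alkene and arrives on the α face because the axial C20 methyl covers the β face, which sets the 8α C–O bond and the 8β methyl.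

Step 15
Reactants: 22 8α,9α-epoxy enoate
Product: 23 benzyl 8α-hydroxy-18-(TBDPS-oxy)-14,15,16-trinorlabd-9(11)-en-13-oate (C9=C11 geometry open)
Conditions: SmI2 (2.5 equiv), THF–MeOH, −78 °C
Reagents that add atoms: none
Why: Samarium diiodide reduction of a γ,δ-epoxy-α,β-unsaturated ester: electron transfer to the enoate expels only the γ oxygen bond (C9–O), the Sm(III) dienolate is protonated at the α-carbon C12, and the C8–O bond keeps its configuration, so the regiochemistry is dictated by the ester and not by cation stability.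

Step 16
Reactants: 23 8α-hydroxy-Δ9(11) ester
Product: 24 benzyl 8α-hydroxy-18-(TBDPS-oxy)-14,15,16-trinorlabdan-13-oate (9α-H)
Conditions: Mn(dpm)3 (10 mol %), Ph(i-PrO)SiH2, t-BuOOH, i-PrOH, rt
Reagents that add atoms: none
Why: Manganese-catalysed HAT hydrogenation puts H• on the exposed C11, and the tertiary C9 radical takes its hydrogen on the α face opposite the two axial methyls C17 and C20, giving 9α-H with the side chain equatorial, the thermodynamically preferred outcome typical of this method; benzyl ester and silyl ether are inert.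

Step 17
Reactants: 24 8α-hydroxy ester
Product: 25 benzyl 8α-acetoxy-18-(TBDPS-oxy)-14,15,16-trinorlabdan-13-oate
Conditions: AcCl, PhNMe2, CH2Cl2, 0 °C → rt
Reagents that add atoms: acetyl chloride, CC(=O)Cl
Why: Acylation of the hindered tertiary alcohol with acetyl chloride and a weak aniline base, the standard method for labdan-8α-ols, done while C13 is still a benzyl ester and C18 a silyl ether so that no activated carboxyl group can lactonise onto O8.

Step 18
Reactants: 25 8α-acetoxy silyl ether
Product: 26 benzyl 8α-acetoxy-18-hydroxy-14,15,16-trinorlabdan-13-oate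
Conditions: TBAF, AcOH, THF, rt → 45 °C
Reagents that add atoms: none
Why: Fluoride cleavage of the Si–O bond, buffered with acetic acid so that neither the tertiary acetate nor the benzyl ester is attacked.

Step 19
Reactants: 26 8α-acetoxy-18-ol
Product: 27 8α-acetoxy-13-benzyloxy-13-oxo-14,15,16-trinorlabdan-18-oic acid
Conditions: CrO3, H2SO4, H2O, acetone, 0 °C
Reagents that add atoms: water, O
Why: Jones oxidation takes the neopentyl primary alcohol through the aldehyde hydrate to the C18 acid, the usual access to resin-acid carboxyl groups; the tertiary acetate and the benzyl ester tolerate the short cold exposure and C4 has no hydrogen to epimerise.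

Step 20
Reactants: 27 C18 acid C13 benzyl ester
Product: 28 (4R,5R,8R,9R,10S)-8α-acetoxy-14,15,16-trinorlabdane-13,18-dioic acid (CNP0196050.1)
Conditions: H2 (1 atm), Pd/C, EtOAc, rt
Reagents that add atoms: none
Why: Neutral hydrogenolysis of the benzyl ester frees the C13 acid without touching the tertiary acetate or any stereocentre.

Compound list

1 | (R)-(−)-carvone | CC1=CC[C@@H](C(C)=C)CC1=O | starting material
2 | (5R)-5-(3-chloroprop-1-en-2-yl)-2-methylcyclohex-2-en-1-one | CC1=CC[C@@H](C(=C)CCl)CC1=O | intermediate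
3 | (5R)-5-(3-acetoxyprop-1-en-2-yl)-2-methylcyclohex-2-en-1-one | CC1=CC[C@@H](C(=C)COC(C)=O)CC1=O | intermediate
4 | (5R)-5-(3-hydroxyprop-1-en-2-yl)-2-methylcyclohex-2-en-1-one | CC1=CC[C@@H](C(=C)CO)CC1=O | intermediate
5 | (5R)-5-[3-(TBDPS-oxy)prop-1-en-2-yl]-2-methylcyclohex-2-en-1-one | CC1=CC[C@@H](C(=C)CO[Si](c2ccccc2)(c2ccccc2)C(C)(C)C)CC1=O | intermediate
6 | iodomethane | CI | starting material
7 | lithium cross-conjugated dienolate of 5 (not isolated) | CC1=CC[C@@H](C(=C)CO[Si](c2ccccc2)(c2ccccc2)C(C)(C)C)C=C1[O-].[Li+] | intermediate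
8 | (5R,6S)-2,6-dimethyl-5-[3-(TBDPS-oxy)prop-1-en-2-yl]cyclohex-2-en-1-one (major trans epimer) | CC1=CC[C@@H](C(=C)CO[Si](c2ccccc2)(c2ccccc2)C(C)(C)C)[C@H](C)C1=O | intermediate
9 | acrolein | C=CC=O | starting material
10 | lithium C9=C10 enolate of 8 (not isolated) | CC1=CC[C@@H](C(=C)CO[Si](c2ccccc2)(c2ccccc2)C(C)(C)C)C(C)=C1[O-].[Li+] | intermediate
11 | (5S,6R)-6-(1-hydroxyprop-2-en-1-yl)-2,6-dimethyl-5-[3-(TBDPS-oxy)prop-1-en-2-yl]cyclohex-2-en-1-one (carbinol epimers) | C=CC(O)[C@@]1(C)[C@H](C(=C)CO[Si](c2ccccc2)(c2ccccc2)C(C)(C)C)CC=C(C)C1=O | intermediate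
12 | (5S,6R)-6-acryloyl-2,6-dimethyl-5-[3-(TBDPS-oxy)prop-1-en-2-yl]cyclohex-2-en-1-one | C=CC(=O)[C@@]1(C)[C@H](C(=C)CO[Si](c2ccccc2)(c2ccccc2)C(C)(C)C)CC=C(C)C1=O | intermediate
13 | 18-(TBDPS-oxy)-11,12,13,14,15,16-hexanorlabd-7-ene-1,9-dione (trans-fused, 4β-Me, 4α-CH2OTBDPS) | CC1=CC[C@@H]2[C@](C)(C(=O)CC[C@@]2(C)CO[Si](c3ccccc3)(c3ccccc3)C(C)(C)C)C1=O | intermediate
14 | potassium C1=C2 enolate of 13 (not isolated) | CC1=CC[C@@H]2[C@](C)(C([O-])=CC[C@@]2(C)CO[Si](c3ccccc3)(c3ccccc3)C(C)(C)C)C1=O.[K+] | intermediate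
15 | Δ1 enol triflate of 13 | CC1=CC[C@@H]2[C@](C)(C(OS(=O)(=O)C(F)(F)F)=CC[C@@]2(C)CO[Si](c3ccccc3)(c3ccccc3)C(C)(C)C)C1=O | intermediate
16 | 18-(TBDPS-oxy)-hexanorlabda-1,7-dien-9-one | CC1=CC[C@@H]2[C@](C)(C=CC[C@@]2(C)CO[Si](c3ccccc3)(c3ccccc3)C(C)(C)C)C1=O | intermediate
17 | 18-(TBDPS-oxy)-hexanorlabdan-9-one (C8 epimers) | CC1CC[C@@H]2[C@](C)(CCC[C@@]2(C)CO[Si](c3ccccc3)(c3ccccc3)C(C)(C)C)C1=O | intermediate
18 | potassium C8=C9 enolate of 17 (not isolated) | CC1=C([O-])[C@@]2(C)CCC[C@@](C)(CO[Si](c3ccccc3)(c3ccccc3)C(C)(C)C)[C@@H]2CC1.[K+] | intermediate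
19 | Δ8(9) enol triflate of 17 | CC1=C(OS(=O)(=O)C(F)(F)F)[C@@]2(C)CCC[C@@](C)(CO[Si](c3ccccc3)(c3ccccc3)C(C)(C)C)[C@@H]2CC1 | intermediate
20 | benzyl acrylate | C=CC(=O)OCc1ccccc1 | starting material
21 | benzyl (11E)-18-(TBDPS-oxy)-14,15,16-trinorlabda-8,11-dien-13-oate | CC1=C(/C=C/C(=O)OCc3ccccc3)[C@@]2(C)CCC[C@@](C)(CO[Si](c3ccccc3)(c3ccccc3)C(C)(C)C)[C@@H]2CC1 | intermediate
22 | benzyl (11E)-8α,9α-epoxy-18-(TBDPS-oxy)-14,15,16-trinorlabd-11-en-13-oate | C[C@]12O[C@@]1(/C=C/C(=O)OCc1ccccc1)[C@@]3(C)CCC[C@@](C)(CO[Si](c4ccccc4)(c4ccccc4)C(C)(C)C)[C@@H]3CC2 | intermediate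
23 | benzyl 8α-hydroxy-18-(TBDPS-oxy)-14,15,16-trinorlabd-9(11)-en-13-oate | C[C@@]1(O)CC[C@@H]2[C@](C)(CCC[C@@]2(C)CO[Si](c3ccccc3)(c3ccccc3)C(C)(C)C)C1=CCC(=O)OCc1ccccc1 | intermediate
24 | benzyl 8α-hydroxy-18-(TBDPS-oxy)-14,15,16-trinorlabdan-13-oate | C[C@@]1(O)CC[C@@H]2[C@](C)(CCC[C@@]2(C)CO[Si](c3ccccc3)(c3ccccc3)C(C)(C)C)[C@H]1CCC(=O)OCc1ccccc1 | intermediate
25 | benzyl 8α-acetoxy-18-(TBDPS-oxy)-14,15,16-trinorlabdan-13-oate | CC(=O)O[C@]1(C)CC[C@@H]2[C@](C)(CCC[C@@]2(C)CO[Si](c3ccccc3)(c3ccccc3)C(C)(C)C)[C@H]1CCC(=O)OCc1ccccc1 | intermediate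
26 | benzyl 8α-acetoxy-18-hydroxy-14,15,16-trinorlabdan-13-oate | CC(=O)O[C@]1(C)CC[C@@H]2[C@](C)(CCC[C@@]2(C)CO)[C@H]1CCC(=O)OCc1ccccc1 | intermediate
27 | 8α-acetoxy-13-benzyloxy-13-oxo-14,15,16-trinorlabdan-18-oic acid | CC(=O)O[C@]1(C)CC[C@@H]2[C@](C)(CCC[C@@]2(C)C(=O)O)[C@H]1CCC(=O)OCc1ccccc1 | intermediate
28 | (4R,5R,8R,9R,10S)-8α-acetoxy-14,15,16-trinorlabdane-13,18-dioic acid | CC(=O)O[C@]1(C)CC[C@@H]2[C@](C)(CCC[C@@]2(C)C(=O)O)[C@H]1CCC(=O)O | target

Total step count: 20. Longest linear sequence: 20 steps, from 1 to 28.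

Steps most likely to fail

Step 8. What may go wrong:
- weak facial discrimination at the planar C4 radical;
- capture of that radical by a second hydrogen atom before ring closure;
- hydride attack on the vinyl ketone.

The fallback sets out from 1 and returns at 13. It makes the same C4 radical by reductive epoxide opening instead of HAT. Carvone 1 is methylated (LDA, MeI) to (5R,6S)-6-methylcarvone F1. The lithium enolate of F1 is added to acrolein 9 to give the aldol adduct F2. mCPBA epoxidises only the isopropenyl group and gives the epoxy alcohol F3 as both epoxide epimers, and Dess–Martin oxidation gives the epoxy vinyl ketone F4. Cp2TiCl (from Cp2TiCl2 and Mn in THF, Nugent–RajanBabu reaction) opens the epoxide to the tertiary C4 radical, which now carries CH2O–TiCp2Cl, a much larger group than a silyl ether. Ring A closes on the vinyl ketone, and aqueous work-up should give the 18-hydroxy dione F5. Silylation of F5 with TBDPSCl and imidazole gives 13.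

Step 13. What may go wrong:
- slow olefin insertion at the C9–Pd centre, which is flanked by quaternary C10 and the C8 methyl;
- competing reduction of the triflate;
- decay of the catalyst.

The fallback sets out from 19 and returns at 21. It inserts the smallest possible partner first and then builds the chain by olefination. Palladium-catalysed methoxycarbonylation (CO, MeOH, Et3N, Pd(OAc)2, dppp, DMF) gives the Δ8-11-oic methyl ester F6. DIBAL-H reduces it to the allylic alcohol F7, and MnO2 gives the enal F8, an analogue of β-cyclocitral. A Horner–Wadsworth–Emmons reaction with benzyl diethylphosphonoacetate (NaH, THF) gives 21.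

Step 17. What may go wrong:
- ring closure of O8 onto the C13 ester (δ-lactonisation) outrunning the slow acylation of the hindered tertiary alcohol.

The fallback sets out from 24 and returns at 28. It removes the electrophilic carbonyl before the acylation. LiAlH4 reduces 24 to the 8α,13-diol F9, and TBDPSCl with imidazole protects only the primary hydroxyl to give the bis-silyl ether F10. AcCl with PhNMe2 gives the tertiary acetate F11, and TBAF with AcOH removes both silyl groups to give the 8α-acetoxy-13,18-diol F12. One Jones oxidation takes both primary alcohols to the acids and gives 28. The acetate on O8 blocks lactol and lactone formation during that oxidation.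

Further compounds

F1 | step 8 | (5R,6S)-6-methylcarvone | CC1=CC[C@@H](C(C)=C)[C@H](C)C1=O
F2 | step 8 | (5S,6R)-6-(1-hydroxyprop-2-en-1-yl)-2,6-dimethyl-5-(prop-1-en-2-yl)cyclohex-2-en-1-one (carbinol epimers) | C=CC(O)[C@@]1(C)[C@H](C(C)=C)CC=C(C)C1=O
F3 | step 8 | epoxy alcohol, 5-(2-methyloxiran-2-yl) analogue of F2 (epoxide epimers) | C=CC(O)[C@@]1(C)[C@H](C2(C)CO2)CC=C(C)C1=O
F4 | step 8 | epoxy vinyl ketone, 6-acryloyl-2,6-dimethyl-5-(2-methyloxiran-2-yl)cyclohex-2-en-1-one | C=CC(=O)[C@@]1(C)[C@H](C2(C)CO2)CC=C(C)C1=O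
F5 | step 8 | 18-hydroxy-11,12,13,14,15,16-hexanorlabd-7-ene-1,9-dione | CC1=CC[C@@H]2[C@](C)(C(=O)CC[C@@]2(C)CO)C1=O
F6 | step 13 | methyl 18-(TBDPS-oxy)-12,13,14,15,16-pentanorlabd-8-en-11-oate | CC1=C(C(=O)OC)[C@@]2(C)CCC[C@@](C)(CO[Si](c3ccccc3)(c3ccccc3)C(C)(C)C)[C@@H]2CC1
F7 | step 13 | 18-(TBDPS-oxy)-12,13,14,15,16-pentanorlabd-8-en-11-ol | CC1=C(CO)[C@@]2(C)CCC[C@@](C)(CO[Si](c3ccccc3)(c3ccccc3)C(C)(C)C)[C@@H]2CC1
F8 | step 13 | 18-(TBDPS-oxy)-12,13,14,15,16-pentanorlabd-8-en-11-al | CC1=C(C=O)[C@@]2(C)CCC[C@@](C)(CO[Si](c3ccccc3)(c3ccccc3)C(C)(C)C)[C@@H]2CC1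
F9 | step 17 | 18-(TBDPS-oxy)-14,15,16-trinorlabdane-8α,13-diol | C[C@@]1(O)CC[C@@H]2[C@](C)(CCC[C@@]2(C)CO[Si](c3ccccc3)(c3ccccc3)C(C)(C)C)[C@H]1CCCO
F10 | step 17 | 13,18-bis(TBDPS-oxy)-14,15,16-trinorlabdan-8α-ol | C[C@@]1(O)CC[C@@H]2[C@](C)(CCC[C@@]2(C)CO[Si](c3ccccc3)(c3ccccc3)C(C)(C)C)[C@H]1CCCO[Si](c1ccccc1)(c1ccccc1)C(C)(C)C
F11 | step 17 | 8α-acetoxy-13,18-bis(TBDPS-oxy)-14,15,16-trinorlabdane | CC(=O)O[C@]1(C)CC[C@@H]2[C@](C)(CCC[C@@]2(C)CO[Si](c3ccccc3)(c3ccccc3)C(C)(C)C)[C@H]1CCCO[Si](c1ccccc1)(c1ccccc1)C(C)(C)C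
F12 | step 17 | 8α-acetoxy-14,15,16-trinorlabdane-13,18-diol | CC(=O)O[C@]1(C)CC[C@@H]2[C@](C)(CCC[C@@]2(C)CO)[C@H]1CCCO
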